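The chain is numbered C1 (benzylic) to C8. The target is a syn-3,5-diol diacetate. O3 sits at the far end of the three-carbon unit C1–C2–C3 attached to the guaiacyl ring, and it is 1,3-related to O5. The plan rests on disconnecting the C3–O bond. A rhenium-oxo catalyst shifts a benzylic, allylic hydroxyl from C1 to C3. Benzaldehyde dimethyl acetal then ties O3 and O5 into an all-equatorial 2-phenyl-1,3-dioxane ring, so one operation sets C3 from the purchased (R)-C5 centre. The precursor is an (E)-1-aryloct-2-ene-1,5-diol, O-benzylated at the phenol and epimeric at C1, reached in three steps.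

Key step: step 4

Remark: the epoxide is used as the purchased single (R) enantiomer, and open-chain compounds keep the C1–C8 numbering of the target.

Design points:
- The precursor alkene is made strictly E, because a Z-allyl unit would let O5 close onto C1.
- The C5 hydroxyl stays free so that it can take up the acetal reagent at once.
- The phenol stays benzylated until the last step, so the acetates go on while no phenolic hydroxyl is exposed.

Step 1
Reactants: 1 (R)-1,2-epoxypentane; 2 lithium acetylide–ethylenediamine complex
Product: 3 (4R)-hept-1-yn-4-ol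
Conditions: 2 (1.5 equiv), DMSO, 0 °C → rt; then H2O
Reagents that add atoms: none
Why: SN2 ring opening of a terminal epoxide by an acetylide should occur only at the unsubstituted carbon, so the C–O bond of the stereocentre is never broken and the (R) centre of 1 is carried over unchanged as C5.

Step 2
Reactants: 3 (4R)-hept-1-yn-4-ol; 4 4-(benzyloxy)-3-methoxybenzaldehyde
Product: 6 (5R)-1-[4-(benzyloxy)-3-methoxyphenyl]oct-2-yne-1,5-diol as both C1 epimers, via dilithio alkynolate 5 (not isolated)
Conditions: n-BuLi (2.1 equiv), THF, −78 → −20 °C; 4, −78 → 0 °C; then H2O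
Reagents that add atoms: none
Why: 1,2-Addition of an alkynyllithium to a non-enolisable aromatic aldehyde: the second equivalent of base metalates the alkyne after the hydroxyl, only the carbanion adds, the benzyl ether is inert, and the new C1 centre needs no control because step 4 erases it.

Step 3
Reactants: 6 (5R)-1-[4-(benzyloxy)-3-methoxyphenyl]oct-2-yne-1,5-diol
Product: 7 (2E,5R)-1-[4-(benzyloxy)-3-methoxyphenyl]oct-2-ene-1,5-diol as both C1 epimers
Conditions: LiAlH4 (3 equiv), THF, 0 → 45 °C; then Na2SO4·10H2O
Reagents that add atoms: none
Why: Alkoxide-directed trans-hydroalumination of a propargylic alcohol followed by aqueous protonolysis should give the E-alkene exclusively, and neither the aryl benzyl ether nor C5 is touched by the hydride.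

Step 4
Reactants: 7 (2E,5R)-1-[4-(benzyloxy)-3-methoxyphenyl]oct-2-ene-1,5-diol; 8 benzaldehyde dimethyl acetal
Product: 10 (2R,4R,6R)-4-{(E)-2-[4-(benzyloxy)-3-methoxyphenyl]ethenyl}-2-phenyl-6-propyl-1,3-dioxane (all-cis), via transposed styryl diol 9 (not isolated)
Conditions: 8 (1.5 equiv) added first, then Re2O7 (3 mol %), CH2Cl2 (0.05 M), −20 °C → rt; then Et3N
Reagents that add atoms: none
Why: The C1 hydroxyl of 7 condenses with Re2O7 to an allyl perrhenate, and a chair-like, strongly polarised [3,3] shift places an oxo oxygen of rhenium on C3, returns the former C1 oxygen to the metal and moves the alkene into conjugation with the arene, which makes diol 9 the favoured regioisomer. The closest known reaction type is the rhenium-oxo 1,3-transposition of allylic alcohols, established for 1-aryl allylic alcohols and, with in situ benzylidene capture, for 2-ene-1,5-diols bearing a primary migrating hydroxyl. The perrhenic acid present exchanges one methoxy group of 8 for O5, loss of methanol gives an oxocarbenium ion, and O3 closes the 1,3-dioxane ring in a 6-endo-trig mode, the C=O+ bond lying inside the ring being formed. Both new stereocentres, C3 (dioxane C4) and the acetal carbon (dioxane C2), are set under thermodynamic control by the fixed (R)-C5 centre, because transposition, acetal exchange and heterolysis of the cinnamylic C3–O bond all remain reversible and the acetal of the anti diol, which must place one group axial or twist, drains into the chair that has propyl, styryl and phenyl equatorial, that is the syn 3,5-relation of the target. The step needs regioselectivity, secured by the conjugation gained and by the fact that only the 3,5-diol can form a six-membered acetal, and chemoselectivity, secured by the E-alkene, which prevents O5 from reaching C1 of the allyl system, and by the allylic oxygen, which deactivates the alkene of 7 toward Prins closure until it has moved away from O5. A cold start, dilution and an amine quench should hold back proton loss from C4 and arene alkylation, the exits that the electron-rich aryl group opens.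

Step 5
Reactants: 10 (2R,4R,6R)-4-{(E)-2-[4-(benzyloxy)-3-methoxyphenyl]ethenyl}-2-phenyl-6-propyl-1,3-dioxane
Product: 11 (2R,4S,6R)-4-{2-[4-(benzyloxy)-3-methoxyphenyl]ethyl}-2-phenyl-6-propyl-1,3-dioxane (all-cis)
Conditions: TsNHNH2 and NaOAc (excess, in portions), DME–H2O, reflux
Reagents that add atoms: none
Why: Diimide reduction: concerted syn transfer of two hydrogens from HN=NH, released by base-induced fragmentation of the sulfonyl hydrazide, saturates the C=C bond without a metal surface, so the cinnamylic C3–O bond, the acetal and the benzyl ether cannot be hydrogenolysed and no stereocentre is touched.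

Step 6
Reactants: 11 (2R,4S,6R)-4-{2-[4-(benzyloxy)-3-methoxyphenyl]ethyl}-2-phenyl-6-propyl-1,3-dioxane
Product: 13 (3S,5R)-1-[4-(benzyloxy)-3-methoxyphenyl]octane-3,5-diyl diacetate, via free syn diol 12 (not isolated)
Conditions: camphor-10-sulfonic acid (10 mol %), MeOH, 40 °C; Et3N, evaporate; then Ac2O, pyridine, DMAP (cat.), CH2Cl2, 0 °C → rt
Reagents that add atoms: acetic anhydride, CC(=O)OC(C)=O
Why: Acid-catalysed transacetalisation to methanol breaks only the bonds at the acetal carbon, so O3 and O5 stay on C3 and C5 with retention (C3 is no longer allylic and cannot ionise), and DMAP-catalysed acetylation of the crude diol then caps both secondary hydroxyls while the phenol is still masked.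

Step 7
Reactants: 13 (3S,5R)-1-[4-(benzyloxy)-3-methoxyphenyl]octane-3,5-diyl diacetate
Product: 14 (3S,5R)-1-(4-hydroxy-3-methoxyphenyl)octane-3,5-diyl diacetate
Conditions: H2 (1 atm), Pd/C (10 wt %), EtOAc, rt
Reagents that add atoms: none
Why: Catalytic hydrogenolysis cleaves only the benzylic C–O bond of the aryl benzyl ether, since both acetates sit on non-benzylic secondary carbons and are inert to H2 over palladium, so the phenol is freed without acyl migration or loss of configuration.

Compound list
1 | (R)-1,2-epoxypentane, (2R)-2-propyloxirane | CCC[C@@H]1CO1 | starting material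
2 | lithium acetylide–ethylenediamine complex | [Li]C#C.NCCN | starting material
3 | (4R)-hept-1-yn-4-ol | CCC[C@H](CC#C)O | intermediate
4 | 4-(benzyloxy)-3-methoxybenzaldehyde (O-benzylvanillin) | O=Cc1ccc(OCc2ccccc2)c(OC)c1 | starting material
5 | O,C-dilithio derivative of (4R)-hept-1-yn-4-ol (not isolated) | CCC[C@H](CC#C[Li])O[Li] | intermediate
6 | (5R)-1-[4-(benzyloxy)-3-methoxyphenyl]oct-2-yne-1,5-diol, both C1 epimers | CCC[C@H](CC#CC(O)c1ccc(OCc2ccccc2)c(OC)c1)O | intermediate
7 | (2E,5R)-1-[4-(benzyloxy)-3-methoxyphenyl]oct-2-ene-1,5-diol, both C1 epimers | CCC[C@H](C/C=C/C(O)c1ccc(OCc2ccccc2)c(OC)c1)O | intermediate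
8 | benzaldehyde dimethyl acetal | COC(OC)c1ccccc1 | starting material
9 | (1E,5R)-1-[4-(benzyloxy)-3-methoxyphenyl]oct-1-ene-3,5-diol, both C3 epimers (not isolated) | CCC[C@H](CC(O)/C=C/c1ccc(OCc2ccccc2)c(OC)c1)O | intermediate
10 | (2R,4R,6R)-4-{(E)-2-[4-(benzyloxy)-3-methoxyphenyl]ethenyl}-2-phenyl-6-propyl-1,3-dioxane, all-cis | CCC[C@@H]1C[C@H](/C=C/c2ccc(OCc3ccccc3)c(OC)c2)O[C@H](c2ccccc2)O1 | intermediate
11 | (2R,4S,6R)-4-{2-[4-(benzyloxy)-3-methoxyphenyl]ethyl}-2-phenyl-6-propyl-1,3-dioxane, all-cis | CCC[C@@H]1C[C@H](CCc2ccc(OCc3ccccc3)c(OC)c2)O[C@H](c2ccccc2)O1 | intermediate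
12 | (3S,5R)-1-[4-(benzyloxy)-3-methoxyphenyl]octane-3,5-diol (not isolated) | CCC[C@H](C[C@H](CCc1ccc(OCc2ccccc2)c(OC)c1)O)O | intermediate
13 | (3S,5R)-1-[4-(benzyloxy)-3-methoxyphenyl]octane-3,5-diyl diacetate | CCC[C@H](C[C@H](CCc1ccc(OCc2ccccc2)c(OC)c1)OC(C)=O)OC(C)=O | intermediate
14 | (3S,5R)-1-(4-hydroxy-3-methoxyphenyl)octane-3,5-diyl diacetate | CCC[C@H](C[C@H](CCc1ccc(O)c(OC)c1)OC(C)=O)OC(C)=O | target

Total step count: 7 (step 6 telescopes acetal cleavage and acetylation in one flask sequence).
Longest linear sequence: 7 steps, from 1 to 14.

Steps most likely to fail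

Step 4. The electron-rich aryl group may let full ionisation of the perrhenate outrun the ordered shift. The outcome could then be eroded by proton loss from C4, by capture of the cation by methanol, by slow leakage through a Z-allyl cation to ring closure between O5 and C1, or by incomplete equilibration of the acetals. The fallback separates transposition from stereocontrol and sets out from 7. Ph3SiOReO3 (cat.) in Et2O at low temperature, without any acetal reagent, isomerises 7 to diol 9, which is now isolated as its C3 epimers. MnO2 in CH2Cl2 oxidises only the cinnamylic hydroxyl to the β-hydroxy enone (1E,5R)-1-[4-(benzyloxy)-3-methoxyphenyl]-5-hydroxyoct-1-en-3-one F1. A Narasaka–Prasad reduction (Et2BOMe, NaBH4, THF–MeOH, −78 °C) delivers hydride to the boron chelate and should give the syn diol (1E,3R,5R)-1-[4-(benzyloxy)-3-methoxyphenyl]oct-1-ene-3,5-diol F2. Diimide as in step 5 saturates the alkene, and the route is rejoined at 12, which is acetylated as in step 6.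

Step 3. Two processes may compete with clean trans-hydroalumination at the temperature the internal alkyne needs: hydride displacement of the activated benzylic aluminate oxygen, and reduction beyond the alkene stage. The fallback makes the alkene by cross-metathesis instead of alkyne reduction and sets out from 1 and 4. CH2=CHMgBr with CuI (cat.) in THF opens 1 at the terminal carbon to (4R)-hept-1-en-4-ol F3. CH2=CHMgBr adds to 4 to give racemic 1-[4-(benzyloxy)-3-methoxyphenyl]prop-2-en-1-ol F4. The second-generation Hoveyda–Grubbs catalyst in CH2Cl2 at 40 °C should then join the two E-selectively, and the route is rejoined at 7.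

Step 5. Disproportionation of diimide may outrun hydrogen transfer to the conjugated, 1,2-disubstituted alkene, leaving conversion incomplete even with repeated charges. The fallback reorganises the end game around one global hydrogenation and sets out from 10. H2 over Pd/C in EtOAc–MeOH should saturate the alkene first and then cleave the benzylidene acetal and the benzyl ether to the triol (3S,5R)-1-(4-hydroxy-3-methoxyphenyl)octane-3,5-diol F5. Ac2O in pyridine gives the triacetate (3S,5R)-1-[4-(acetyloxy)-3-methoxyphenyl]octane-3,5-diyl diacetate F6. NH4OAc in aqueous MeOH at rt removes only the more electrophilic aryl acetate, and the route is rejoined at 14.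

Further compounds
F1 | step 4 | (1E,5R)-1-[4-(benzyloxy)-3-methoxyphenyl]-5-hydroxyoct-1-en-3-one | CCC[C@H](CC(=O)/C=C/c1ccc(OCc2ccccc2)c(OC)c1)O
F2 | step 4 | (1E,3R,5R)-1-[4-(benzyloxy)-3-methoxyphenyl]oct-1-ene-3,5-diol | CCC[C@H](C[C@H](/C=C/c1ccc(OCc2ccccc2)c(OC)c1)O)O
F3 | step 3 | (4R)-hept-1-en-4-ol | CCC[C@H](CC=C)O
F4 | step 3 | 1-[4-(benzyloxy)-3-methoxyphenyl]prop-2-en-1-ol (racemic) | C=CC(O)c1ccc(OCc2ccccc2)c(OC)c1
F5 | step 5 | (3S,5R)-1-(4-hydroxy-3-methoxyphenyl)octane-3,5-diol | CCC[C@H](C[C@H](CCc1ccc(O)c(OC)c1)O)O
F6 | step 5 | (3S,5R)-1-[4-(acetyloxy)-3-methoxyphenyl]octane-3,5-diyl diacetate | CCC[C@H](C[C@H](CCc1ccc(OC(C)=O)c(OC)c1)OC(C)=O)OC(C)=O
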